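**Retrosynthetic overview**
- The target is reached by global removal of three methoxymethyl (MOM) ethers from the (3S)-3-aryl-3,5,7-tris(MOM-oxy)chroman-4-one.
- Key disconnection C3–C1′: that compound comes from racemic 3,5,7-tris(MOM-oxy)chroman-4-one and 1-bromo-2,4-dimethoxy-3-prenylbenzene by an enantioselective, stereoconvergent palladium-catalysed enolate arylation.
- Enabling feature: C3 of ring C is the only hydrogen-bearing α-carbon of the C4 ketone (the other flank is C4a of ring A) and becomes fully substituted, so both enantiomers of the ketone pass through one planar enolate and the product can neither epimerise nor react twice.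
- The ketone comes from 5,7-dihydroxychroman-4-one (MOM protection, C3 hydroxylation, MOM protection); the aryl bromide comes from 1-bromo-2,4-dimethoxybenzene by lithiation at C3 between the two methoxy groups and prenylation.
- Ring order: rings A and C are bought fused in the chromanone and ring B is bought as the bromoarene; no ring is formed in the route.

Key step: step 5

Assumption: 5,7-dihydroxychroman-4-one is taken as a catalogue compound, and the sense of induction in step 5 is assumed to be adjustable by the choice of ligand antipode.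

**Route**

Step 1
Reactants: 1 5,7-dihydroxychroman-4-one
Product: 3 5,7-bis(methoxymethoxy)chroman-4-one, via disodium bisphenoxide 2 (not isolated)
Conditions: NaH (2.2 equiv), THF–DMF, 0 °C; then MOMCl (2.3 equiv), 0 °C to rt
Reagents that add atoms: chloromethyl methyl ether (MOMCl), COCCl
Why: Williamson ether synthesis: both phenols, including the hydrogen-bonded 5-OH, are far more acidic than C3–H, so the bisphenoxide should be O-alkylated cleanly.

Step 2
Reactants: 3 5,7-bis(methoxymethoxy)chroman-4-one
Product: 5 rac-3-hydroxy-5,7-bis(methoxymethoxy)chroman-4-one, via sodium enolate 4 (not isolated)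
Conditions: NaN(SiMe3)2, THF, −78 °C; then 2-(phenylsulfonyl)-3-phenyloxaziridine, −78 °C; AcOH quench
Reagents that add atoms: 2-(phenylsulfonyl)-3-phenyloxaziridine, O=S(=O)(c1ccccc1)N1OC1c1ccccc1
Why: Davis oxidation (electrophilic hydroxylation of a ketone enolate by an N-sulfonyloxaziridine) at C3, the only enolisable position; the racemic carbinol is sufficient because this centre is erased again in step 5.

Step 3
Reactants: 5 rac-3-hydroxy-5,7-bis(methoxymethoxy)chroman-4-one
Product: 6 rac-3,5,7-tris(methoxymethoxy)chroman-4-one
Conditions: MOMCl, i-Pr2NEt, Bu4NI (cat.), CH2Cl2, 0 to 40 °C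
Reagents that add atoms: chloromethyl methyl ether (MOMCl), COCCl
Why: O-alkylation of the secondary α-hydroxy ketone under a mild amine base should give the small, base-stable acetal without α-ketol isomerisation.

Step 4
Reactants: 7 1-bromo-2,4-dimethoxybenzene
Product: 9 1-bromo-2,4-dimethoxy-3-(3-methylbut-2-en-1-yl)benzene, via aryllithium 8 (not isolated)
Conditions: LiN(i-Pr)2, THF, −78 °C; then CuBr·SMe2 (10 mol %), prenyl bromide, −78 to 0 °C
Reagents that add atoms: 1-bromo-3-methylbut-2-ene (prenyl bromide), CC(C)=CCBr
Why: Directed ortho-metalation by the amide base (no bromine–lithium exchange) should occur at C3, acidified by both flanking methoxy groups, and copper-catalysed SN2 allylation at the primary carbon of prenyl bromide should install the side chain with the aryl bromide intact.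

Step 5
Reactants: 6 rac-3,5,7-tris(methoxymethoxy)chroman-4-one; 9 1-bromo-2,4-dimethoxy-3-(3-methylbut-2-en-1-yl)benzene
Product: 11 (3S)-3-[2,4-dimethoxy-3-(3-methylbut-2-en-1-yl)phenyl]-3,5,7-tris(methoxymethoxy)chroman-4-one, via sodium enolate 10 (not isolated)
Conditions: Pd2(dba)3 (2.5 mol %), SEGPHOS (6 mol %; antipode chosen for the 3S product), NaOtBu (1.5 equiv), toluene, 80 °C
Reagents that add atoms: none
Why: Proposed new method: NaOtBu converts both enantiomers of 6 into the single planar sodium enolate 10, the aryl bromide 9 adds oxidatively to the zerovalent palladium–bisphosphine complex, the enolate displaces bromide at palladium, and C–C reductive elimination from the C3-bound palladium enolate forms the C3–C1′ bond. The closest known reaction type is the palladium-catalysed enantioselective α-arylation of 2-alkyl- and 2-fluoro-1-tetralones and 1-indanones with aryl bromides or triflates to quaternary α-aryl ketones; an α-(alkoxymethoxy)chromanone has not been shown in it, and the reasoning is that the oxygen substituent, like fluorine, is small and acidifies C3–H. No ring is closed in this step. The new C3 stereocentre is set under catalyst control by the axially chiral bisphosphine, which differentiates the two enolate faces in the reductive elimination; the ligand antipode that leads to (3S) is to be fixed by a first experiment, and the step is stereoconvergent because the substrate stereocentre is erased in 10. The selectivity needed (C- over O-arylation, a single site, no second arylation) is secured by the substrate: C3 is the only α-carbon that bears hydrogen, the product has none left, and the retro-oxa-Michael opening of 10 is reversible and returns to 10.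

Step 6
Reactants: 11 (3S)-3-[2,4-dimethoxy-3-(3-methylbut-2-en-1-yl)phenyl]-3,5,7-tris(methoxymethoxy)chroman-4-one
Product: 12 (3S)-3-[2,4-dimethoxy-3-(3-methylbut-2-en-1-yl)phenyl]-3,5,7-trihydroxychroman-4-one
Conditions: 3 M HCl (aq), MeOH–THF, 40 °C
Reagents that add atoms: none
Why: Acid-catalysed acetal exchange with methanol should remove all three MOM groups; the aryl methyl ethers and the prenyl group (flanked by two OMe, no free ortho phenol) should persist, and the quaternary C3 carbinol, deactivated toward ionisation by the adjacent C4 carbonyl, keeps its configuration.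

**Compound list**
1 | 5,7-dihydroxychroman-4-one | O=C1CCOc2cc(O)cc(O)c12 | starting material
2 | disodium 4-oxo-3,4-dihydro-2H-chromene-5,7-diolate | [Na+].[Na+].[O-]c1cc([O-])c2C(=O)CCOc2c1 | intermediate
3 | 5,7-bis(methoxymethoxy)chroman-4-one | COCOc1cc(OCOC)c2C(=O)CCOc2c1 | intermediate
4 | sodium 5,7-bis(methoxymethoxy)-2H-chromen-4-olate | [Na+].[O-]C1=CCOc2cc(OCOC)cc(OCOC)c12 | intermediate
5 | rac-3-hydroxy-5,7-bis(methoxymethoxy)chroman-4-one (racemate) | COCOc1cc(OCOC)c2C(=O)C(O)COc2c1 | intermediate
6 | rac-3,5,7-tris(methoxymethoxy)chroman-4-one (racemate) | COCOC1COc2cc(OCOC)cc(OCOC)c2C1=O | intermediate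
7 | 1-bromo-2,4-dimethoxybenzene | COc1ccc(Br)c(OC)c1 | starting material
8 | (3-bromo-2,6-dimethoxyphenyl)lithium | COc1ccc(Br)c(OC)c1[Li] | intermediate
9 | 1-bromo-2,4-dimethoxy-3-(3-methylbut-2-en-1-yl)benzene | COc1ccc(Br)c(OC)c1CC=C(C)C | intermediate
10 | sodium 3,5,7-tris(methoxymethoxy)-2H-chromen-4-olate | [Na+].[O-]C1=C(OCOC)COc2cc(OCOC)cc(OCOC)c12 | intermediate
11 | (3S)-3-[2,4-dimethoxy-3-(3-methylbut-2-en-1-yl)phenyl]-3,5,7-tris(methoxymethoxy)chroman-4-one | COc1ccc([C@]2(OCOC)COc3cc(OCOC)cc(OCOC)c3C2=O)c(OC)c1CC=C(C)C | intermediate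
12 | (3S)-3-[2,4-dimethoxy-3-(3-methylbut-2-en-1-yl)phenyl]-3,5,7-trihydroxychroman-4-one | COc1ccc([C@]2(O)COc3cc(O)cc(O)c3C2=O)c(OC)c1CC=C(C)C | target

**Step count and risks**
Total steps: 6. Longest linear sequence: 5 (steps 1, 2, 3, 5, 6).

Steps most likely to fail:

1. Step 5 (proposed new method). The risk is slow C–C reductive elimination at the crowded, oxygen-substituted palladium enolate, so that β-hydride elimination toward the chromone and hydrodebromination compete, or weak discrimination of the two enolate faces. The fallback uses known chemistry, the enantioselective N-heterocyclic-carbene-catalysed intramolecular crossed benzoin reaction of an aldehyde with a ketone, which is documented for 3-aryl-3-hydroxychroman-4-ones and closes the C3–C4 bond of ring C instead. It sets out from 9 and comes back at 12. Bromine–lithium exchange on 9 (n-BuLi, THF, −78 °C) should give [2,4-dimethoxy-3-(3-methylbut-2-en-1-yl)phenyl]lithium F1, which is acylated with 2-chloro-N-methoxy-N-methylacetamide to 2-chloro-1-[2,4-dimethoxy-3-(3-methylbut-2-en-1-yl)phenyl]ethan-1-one F2. Commercial 2,4,6-trihydroxybenzaldehyde is converted with MOMCl and i-Pr2NEt into 2-hydroxy-4,6-bis(methoxymethoxy)benzaldehyde F3. Its remaining phenol is alkylated by F2 (K2CO3, KI, acetone, rt) to 2-{2-[2,4-dimethoxy-3-(3-methylbut-2-en-1-yl)phenyl]-2-oxoethoxy}-4,6-bis(methoxymethoxy)benzaldehyde F4. A chiral aminoindanol-derived triazolium salt (10 mol %) with Et3N in toluene at rt should cyclise F4 to (3S)-3-[2,4-dimethoxy-3-(3-methylbut-2-en-1-yl)phenyl]-3-hydroxy-5,7-bis(methoxymethoxy)chroman-4-one F5, the catalyst antipode being chosen for (3S). The conditions of step 6 applied to F5 should give 12.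

2. Step 6. The risk is that the tertiary alkyl acetal solvolyses more slowly than the two aryl acetals, and forcing the acid may cause loss of water from the tertiary benzylic carbinol toward the isoflavone or addition of HCl or methanol to the prenyl alkene. The fallback changes the protecting group on O-3 to a far more labile acetal; it sets out from 5 and comes back at 12. Compound 5 is treated with ethyl vinyl ether and pyridinium p-toluenesulfonate (CH2Cl2, rt) to give rac-3-(1-ethoxyethoxy)-5,7-bis(methoxymethoxy)chroman-4-one F6 (mixture of acetal epimers). Under the conditions of step 5, sodium 3-(1-ethoxyethoxy)-5,7-bis(methoxymethoxy)-2H-chromen-4-olate F7 should be arylated by 9 to (3S)-3-[2,4-dimethoxy-3-(3-methylbut-2-en-1-yl)phenyl]-3-(1-ethoxyethoxy)-5,7-bis(methoxymethoxy)chroman-4-one F8. The 1-ethoxyethyl acetal and the two aryl MOM ethers should then all be cleaved at rt (0.5 M HCl, MeOH) to give 12.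

3. Step 2. The risk is expulsion of the ring aryloxide from the metal enolate (retro-oxa-Michael ring opening), addition of the enolate to the sulfonimine by-product, and over-oxidation. The fallback replaces the low-temperature enolate oxidation by a hypervalent-iodine α-hydroxylation in protic medium, where a ring-opened phenoxide can reclose; it sets out from 3 and comes back at 5. PhI(OAc)2 with KOH in MeOH (0 °C to rt) should give 4,4-dimethoxy-5,7-bis(methoxymethoxy)chroman-3-ol F9. Brief hydrolysis of its very labile benzylic ketal (5 % aqueous oxalic acid, THF, rt), which should leave the aryl MOM ethers in place, returns 5.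

**Further compounds**
F1 | step 5 | [2,4-dimethoxy-3-(3-methylbut-2-en-1-yl)phenyl]lithium | COc1ccc([Li])c(OC)c1CC=C(C)C
F2 | step 5 | 2-chloro-1-[2,4-dimethoxy-3-(3-methylbut-2-en-1-yl)phenyl]ethan-1-one | COc1ccc(C(=O)CCl)c(OC)c1CC=C(C)C
F3 | step 5 | 2-hydroxy-4,6-bis(methoxymethoxy)benzaldehyde | COCOc1cc(O)c(C=O)c(OCOC)c1
F4 | step 5 | 2-{2-[2,4-dimethoxy-3-(3-methylbut-2-en-1-yl)phenyl]-2-oxoethoxy}-4,6-bis(methoxymethoxy)benzaldehyde | COc1ccc(C(=O)COc2cc(OCOC)cc(OCOC)c2C=O)c(OC)c1CC=C(C)C
F5 | step 5 | (3S)-3-[2,4-dimethoxy-3-(3-methylbut-2-en-1-yl)phenyl]-3-hydroxy-5,7-bis(methoxymethoxy)chroman-4-one | COc1ccc([C@]2(O)COc3cc(OCOC)cc(OCOC)c3C2=O)c(OC)c1CC=C(C)C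
F6 | step 6 | rac-3-(1-ethoxyethoxy)-5,7-bis(methoxymethoxy)chroman-4-one (mixture of acetal epimers) | CCOC(C)OC1COc2cc(OCOC)cc(OCOC)c2C1=O
F7 | step 6 | sodium 3-(1-ethoxyethoxy)-5,7-bis(methoxymethoxy)-2H-chromen-4-olate | [Na+].[O-]C1=C(OC(C)OCC)COc2cc(OCOC)cc(OCOC)c12
F8 | step 6 | (3S)-3-[2,4-dimethoxy-3-(3-methylbut-2-en-1-yl)phenyl]-3-(1-ethoxyethoxy)-5,7-bis(methoxymethoxy)chroman-4-one (mixture of acetal epimers) | COc1ccc([C@]2(OC(C)OCC)COc3cc(OCOC)cc(OCOC)c3C2=O)c(OC)c1CC=C(C)C
F9 | step 2 | 4,4-dimethoxy-5,7-bis(methoxymethoxy)chroman-3-ol (racemate) | COCOc1cc(OCOC)c2c(c1)OCC(O)C2(OC)OC
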